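## Retrosynthetic overview

1. The bicyclo[2.2.2]octane and its spiro centre are formed last, by an intermolecular [4+2] union of (R)-sorbicillinol (diene C6=C1–C2=C3) with an exo-methylene dioxanone dienophile (CH2 to C6, O-bearing carbon to C3).
2. (R)-Sorbicillinol comes from its 5-O-acetate, which comes from sorbicillin by Wessely acetoxylative dearomatisation and resolution.
3. Key fragment-joining C–C bond: the sorbyl C2′–C3′ bond, made by an intermolecular lithium-enolate aldol of bis-MOM clavatol (from 2,4-dimethylresorcinol and AcOH) with crotonaldehyde, then dehydration.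
4. The dienophile comes from methyl 3-epi-shikimate (Mitsunobu inversion at C3 of diacetal-protected methyl shikimate) and a diazophosphonoacetate (Rh carbenoid O–H insertion), then lactonisation onto O4 and Horner–Wadsworth–Emmons methylenation.
5. Ring order: aromatic ring (bought) → dearomatised cyclohexadienone; dioxanone ring on the shikimate cyclohexene; bicyclo[2.2.2]octane and spiro junction last.

Assumption: enol/keto tautomers of the β-triketone units count as one compound; sorbicillinol atoms are numbered C1 (acyl-bearing) to C6 (ring CH) with the carbinol carbon as C5, and shikimate numbering is kept for the carbocycle.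

## Route

Step 1
Reactants: 1 2,4-dimethylbenzene-1,3-diol
Product: 2 1-(2,4-dihydroxy-3,5-dimethylphenyl)ethan-1-one (clavatol)
Conditions: AcOH, BF3·OEt2, 90 °C
Reagents that add atoms: acetic acid CC(=O)O
Why: Friedel–Crafts (Nencki-type) C-acylation goes to the only ring position that is ortho to one hydroxyl and para to the other, giving the chelated o-hydroxyaryl methyl ketone with no stereocentre.

Step 2
Reactants: 2 clavatol
Product: 3 1-[2,4-bis(methoxymethoxy)-3,5-dimethylphenyl]ethan-1-one
Conditions: NaH, MOMCl, DMF, 0 °C → rt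
Reagents that add atoms: chloromethyl methyl ether COCCl
Why: Williamson-type O-alkylation of both phenoxides removes the acidic OH groups so that the methyl ketone can be enolised cleanly in the next step.

Step 3
Reactants: 3 1-[2,4-bis(methoxymethoxy)-3,5-dimethylphenyl]ethan-1-one; 4 (E)-but-2-enal (crotonaldehyde)
Product: 5 (E)-1-[2,4-bis(methoxymethoxy)-3,5-dimethylphenyl]-3-hydroxyhex-4-en-1-one (racemic)
Conditions: LiN(i-Pr)2 (LDA), THF, −78 °C; then 4, −78 °C; AcOH quench
Reagents that add atoms: none
Why: directed intermolecular aldol addition of the kinetic lithium enolate to the enal carbonyl (1,2-addition at −78 °C) joins the C8 aryl ketone and the C4 aldehyde through the C2′–C3′ bond, the new carbinol centre being racemic and destroyed in step 4.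

Step 4
Reactants: 5 (E)-1-[2,4-bis(methoxymethoxy)-3,5-dimethylphenyl]-3-hydroxyhex-4-en-1-one
Product: 7 (2E,4E)-1-[2,4-bis(methoxymethoxy)-3,5-dimethylphenyl]hexa-2,4-dien-1-one, via allylic mesylate 6 (not isolated)
Conditions: MsCl, Et3N, CH2Cl2, 0 °C → rt
Reagents that add atoms: none
Why: mesylation followed by E1cB elimination of the β-sulfonyloxy ketone gives the fully conjugated dienone with the thermodynamically preferred 2E,4E geometry while the phenols stay protected.

Step 5
Reactants: 7 (2E,4E)-1-[2,4-bis(methoxymethoxy)-3,5-dimethylphenyl]hexa-2,4-dien-1-one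
Product: 8 sorbicillin [(2E,4E)-1-(2,4-dihydroxy-3,5-dimethylphenyl)hexa-2,4-dien-1-one]
Conditions: HCl (3 M in MeOH), 40 °C
Reagents that add atoms: none
Why: acid-catalysed acetal exchange (methanolysis of the two MOM ethers) frees both phenols, the dienone being stable to dilute acid.

Step 6
Reactants: 8 sorbicillin
Product: 9 rac-5-O-acetylsorbicillinol [6-acetoxy-3-hydroxy-2,6-dimethyl-4-[(2E,4E)-hexa-2,4-dienoyl]cyclohexa-2,4-dien-1-one]
Conditions: Pb(OAc)4, AcOH/CH2Cl2, 0 °C → rt
Reagents that add atoms: lead tetraacetate CC(=O)O[Pb](OC(C)=O)(OC(C)=O)OC(C)=O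
Why: Wessely acetoxylative dearomatisation, in which tetravalent lead bound to the 4-OH delivers acetate to the methyl-bearing ortho carbon C5 and leaves as divalent lead, gives the o-quinol acetate with a racemic quaternary centre (minor C3 regioisomer removed on silica).

Step 7
Reactants: 9 rac-5-O-acetylsorbicillinol
Product: 10 (R)-5-O-acetylsorbicillinol [(6R)-6-acetoxy-3-hydroxy-2,6-dimethyl-4-[(2E,4E)-hexa-2,4-dienoyl]cyclohexa-2,4-dien-1-one]
Conditions: preparative HPLC, amylose tris(3,5-dimethylphenylcarbamate) phase, hexane/i-PrOH, rt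
Reagents that add atoms: none
Why: chromatographic resolution of the enantiomers (no bond is changed) supplies the 5R antipode that maps onto the carbinol centre of the target, its configuration being assigned by CD and X-ray analysis.

Step 8
Reactants: 11 (−)-shikimic acid
Product: 12 methyl shikimate
Conditions: MeOH, CSA (cat.), reflux
Reagents that add atoms: methanol CO
Why: Fischer esterification installs the methyl ester of the target without touching the three carbinol centres taken from the chiral pool.

Step 9
Reactants: 12 methyl shikimate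
Product: 13 methyl shikimate 4,5-O-butane-2,3-diacetal (both OMe axial; free 3-OH)
Conditions: butane-2,3-dione, HC(OMe)3, CSA (cat.), MeOH, reflux
Reagents that add atoms: butane-2,3-dione CC(=O)C(C)=O; trimethyl orthoformate COC(OC)OC (source of the two OMe groups, in exchange with the solvent methanol CO)
Why: butane-2,3-diacetal formation under thermodynamic control selects the trans-diequatorial 4,5-diol, the two acetal centres being fixed by the anomeric effect, so that only the allylic 3-OH stays free.

Step 10
Reactants: 13 methyl shikimate 4,5-O-butane-2,3-diacetal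
Product: 14 methyl 3-epi-shikimate 4,5-O-butane-2,3-diacetal 3-O-(4-nitrobenzoate)
Conditions: 4-O2NC6H4CO2H, PPh3, DIAD, THF, 0 °C → rt
Reagents that add atoms: 4-nitrobenzoic acid O=C(O)c1ccc(cc1)[N+](=O)[O-]
Why: Mitsunobu esterification displaces the activated pseudoaxial allylic C3 oxygen by SN2 with inversion, which sets the 3,4-trans (3-epi) configuration that the target carries at its ether-bearing carbon.

Step 11
Reactants: 14 methyl 3-epi-shikimate 4,5-O-butane-2,3-diacetal 3-O-(4-nitrobenzoate)
Product: 15 methyl 3-epi-shikimate 4,5-O-butane-2,3-diacetal (free 3-OH)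
Conditions: K2CO3 (cat.), MeOH, 0 °C → rt
Reagents that add atoms: none
Why: base-catalysed transesterification cleaves the activated aryl ester at the acyl carbon, so C3 keeps its inverted configuration and the methyl ester is unchanged.

Step 12
Reactants: 16 trimethyl phosphonoacetate
Product: 17 methyl 2-diazo-2-(dimethoxyphosphoryl)acetate
Conditions: 4-AcNHC6H4SO2N3, DBU, MeCN, 0 °C → rt
Reagents that add atoms: 4-acetamidobenzenesulfonyl azide CC(=O)Nc1ccc(cc1)S(=O)(=O)N=[N+]=[N-]
Why: Regitz diazo transfer to the doubly activated methylene gives the stabilised diazo compound needed as carbenoid precursor.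

Step 13
Reactants: 15 methyl 3-epi-shikimate 4,5-O-butane-2,3-diacetal; 17 methyl 2-diazo-2-(dimethoxyphosphoryl)acetate
Product: 18 methyl 3-O-[(dimethoxyphosphoryl)(methoxycarbonyl)methyl]-3-epi-shikimate 4,5-O-butane-2,3-diacetal (about 1:1 epimers at the P-bearing carbon)
Conditions: Rh2(OAc)4 (2 mol %), benzene, 80 °C, slow addition of 17
Reagents that add atoms: none
Why: O–H insertion of the divalent rhodium carbenoid forms the hindered ether without breaking the C3–O bond (retention at C3), and the new phosphonate-bearing centre is a mixture that is erased in step 15.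

Step 14
Reactants: 18 methyl 3-O-[(dimethoxyphosphoryl)(methoxycarbonyl)methyl]-3-epi-shikimate 4,5-O-butane-2,3-diacetal
Product: 20 3-(dimethoxyphosphoryl)-1,4-dioxan-2-one trans-fused to methyl 3-epi-shikimate, via diol 19 (not isolated)
Conditions: TFA/H2O (9:1), rt; evaporate; then CSA (cat.), toluene, 70 °C, 4 Å MS
Reagents that add atoms: none
Why: acid hydrolysis of the diacetal followed by acid-catalysed lactonisation (intramolecular transesterification) of the activated α-alkoxy-α-phosphono ester closes onto the trans 4-OH, the only hydroxyl that can give a six-membered ring, leaving 5-OH free.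

Step 15
Reactants: 20 3-(dimethoxyphosphoryl)-1,4-dioxan-2-one trans-fused to methyl 3-epi-shikimate
Product: 21 3-methylidene-1,4-dioxan-2-one trans-fused to methyl 3-epi-shikimate (scytolide skeleton; 3S,4S,5R)
Conditions: HCHO (37 % aq.), K2CO3, THF, 0 °C
Reagents that add atoms: formaldehyde C=O
Why: Horner–Wadsworth–Emmons methylenation of the readily deprotonated α-phosphono lactone under mild base creates the exocyclic enol-ether alkene and removes the epimeric phosphonate centre.

Step 16
Reactants: 10 (R)-5-O-acetylsorbicillinol; 21 3-methylidene-1,4-dioxan-2-one trans-fused to methyl 3-epi-shikimate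
Product: 23 target spiro cycloadduct CNP0259039.2, via (R)-sorbicillinol 22 (not isolated)
Conditions: KOH, THF/H2O (9:1), 0 °C; then 1 M HCl to pH 3, CH2Cl2, 21 (2.5 equiv, excess recovered), 0 °C → rt, 24 h; preparative HPLC
Reagents that add atoms: none
Why: base cleaves the α-ketol acetate and acidification releases sorbicillinol 22, which is trapped by excess 21 in a Diels–Alder reaction in which the dienophile adds to the diene face carrying the C5 hydroxyl, CH2 bonds to C6 and the oxygenated carbon to C3, the lactone carbonyl sits endo over C1–C2 and the new bond to C3 is formed on the dienophile face syn to H-3 of the shikimate ring, so that both bridgeheads and the spiro centre are set and the exo and other facial isomers are removed by HPLC.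

## Compound list

1 | 2,4-dimethylbenzene-1,3-diol (2,4-dimethylresorcinol) | Cc1ccc(O)c(C)c1O | starting material
2 | 1-(2,4-dihydroxy-3,5-dimethylphenyl)ethan-1-one (clavatol) | CC(=O)c1cc(C)c(O)c(C)c1O | intermediate
3 | 1-[2,4-bis(methoxymethoxy)-3,5-dimethylphenyl]ethan-1-one | CC(=O)c1cc(C)c(OCOC)c(C)c1OCOC | intermediate
4 | (E)-but-2-enal (crotonaldehyde) | C/C=C/C=O | starting material
5 | (E)-1-[2,4-bis(methoxymethoxy)-3,5-dimethylphenyl]-3-hydroxyhex-4-en-1-one (racemic) | C/C=C/C(O)CC(=O)c1cc(C)c(OCOC)c(C)c1OCOC | intermediate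
6 | 3-O-methanesulfonate of 5 (allylic mesylate; not isolated) | C/C=C/C(OS(C)(=O)=O)CC(=O)c1cc(C)c(OCOC)c(C)c1OCOC | intermediate
7 | (2E,4E)-1-[2,4-bis(methoxymethoxy)-3,5-dimethylphenyl]hexa-2,4-dien-1-one | C/C=C/C=C/C(=O)c1cc(C)c(OCOC)c(C)c1OCOC | intermediate
8 | sorbicillin [(2E,4E)-1-(2,4-dihydroxy-3,5-dimethylphenyl)hexa-2,4-dien-1-one] | C/C=C/C=C/C(=O)c1cc(C)c(O)c(C)c1O | intermediate
9 | rac-5-O-acetylsorbicillinol [6-acetoxy-3-hydroxy-2,6-dimethyl-4-[(2E,4E)-hexa-2,4-dienoyl]cyclohexa-2,4-dien-1-one] | C/C=C/C=C/C(=O)C1=CC(C)(OC(C)=O)C(=O)C(C)=C1O | intermediate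
10 | (R)-5-O-acetylsorbicillinol [(6R)-6-acetoxy-3-hydroxy-2,6-dimethyl-4-[(2E,4E)-hexa-2,4-dienoyl]cyclohexa-2,4-dien-1-one] | C/C=C/C=C/C(=O)C1=C[C@@](C)(OC(C)=O)C(=O)C(C)=C1O | intermediate
11 | (−)-shikimic acid [(3R,4S,5R)-3,4,5-trihydroxycyclohex-1-ene-1-carboxylic acid] | O[C@@H]1C=C(C(=O)O)C[C@@H](O)[C@@H]1O | starting material
12 | methyl shikimate | O[C@@H]1C=C(C(=O)OC)C[C@@H](O)[C@@H]1O | intermediate
13 | methyl shikimate 4,5-O-butane-2,3-diacetal [methyl 4,5-O-(2,3-dimethoxybutane-2,3-diyl)shikimate; both OMe axial; free 3-OH] | O[C@@H]1C=C(C(=O)OC)C[C@H]2O[C@](C)(OC)[C@@](C)(OC)O[C@H]12 | intermediate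
14 | methyl 3-epi-shikimate 4,5-O-butane-2,3-diacetal 3-O-(4-nitrobenzoate) | O=C(O[C@H]1C=C(C(=O)OC)C[C@H]2O[C@](C)(OC)[C@@](C)(OC)O[C@H]12)c1ccc(cc1)[N+](=O)[O-] | intermediate
15 | methyl 3-epi-shikimate 4,5-O-butane-2,3-diacetal (free 3-OH; 3,4-trans) | O[C@H]1C=C(C(=O)OC)C[C@H]2O[C@](C)(OC)[C@@](C)(OC)O[C@H]12 | intermediate
16 | trimethyl phosphonoacetate | COC(=O)CP(=O)(OC)OC | starting material
17 | methyl 2-diazo-2-(dimethoxyphosphoryl)acetate | COC(=O)C(=[N+]=[N-])P(=O)(OC)OC | intermediate
18 | methyl 3-O-[(dimethoxyphosphoryl)(methoxycarbonyl)methyl]-3-epi-shikimate 4,5-O-butane-2,3-diacetal (epimer mixture at the P-bearing carbon) | COC(=O)C(O[C@H]1C=C(C(=O)OC)C[C@H]2O[C@](C)(OC)[C@@](C)(OC)O[C@H]12)P(=O)(OC)OC | intermediate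
19 | methyl 3-O-[(dimethoxyphosphoryl)(methoxycarbonyl)methyl]-3-epi-shikimate (4,5-diol; epimer mixture; not isolated) | COC(=O)C(O[C@H]1C=C(C(=O)OC)C[C@@H](O)[C@@H]1O)P(=O)(OC)OC | intermediate
20 | 3-(dimethoxyphosphoryl)-1,4-dioxan-2-one trans-fused to methyl 3-epi-shikimate (ether O at C3; lactone O at C4; free 5-OH; epimer mixture at the P-bearing carbon) | COP(=O)(OC)C1O[C@H]2C=C(C(=O)OC)C[C@@H](O)[C@@H]2OC1=O | intermediate
21 | 3-methylidene-1,4-dioxan-2-one trans-fused to methyl 3-epi-shikimate (scytolide skeleton; 3S,4S,5R; enol-ether O at C3; lactone O at C4; free 5-OH) | C=C1O[C@H]2C=C(C(=O)OC)C[C@@H](O)[C@@H]2OC1=O | intermediate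
22 | (R)-sorbicillinol [(6R)-3,6-dihydroxy-2,6-dimethyl-4-[(2E,4E)-hexa-2,4-dienoyl]cyclohexa-2,4-dien-1-one; not isolated] | C/C=C/C=C/C(=O)C1=C[C@@](C)(O)C(=O)C(C)=C1O | intermediate
23 | target CNP0259039.2: endo cycloadduct of 22 and 21 (sorbicillinol-derived C3 S; C5 R with OH toward the spiro bridge; C6 R; spiro carbon S with lactone C=O toward the enolised diketone bridge; carbocycle 3S,4S,5R) | C/C=C/C=C/C(O)=C1/C(=O)[C@@]2(C)C(=O)[C@](C)(O)[C@@H]1C[C@]21O[C@H]2C=C(C(=O)OC)C[C@@H](O)[C@@H]2OC1=O | target

## Step count and risks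

Total step count: 16 (15 bond-changing steps and one chromatographic resolution).
Longest linear sequence: 8 steps (steps 1–7 then 16; the shikimate branch, steps 8–11 and 13–16, is equally long).

Three steps most likely to fail:

Step 16 (cycloaddition). Free sorbicillinol dimerises readily, and the exo and other facial isomers lower the yield of the wanted adduct. The fallback sets out from 10 and 21 and inverts the order of events. The acetate 10, which does not dimerise at a useful rate, is heated with 21 as the diene (toluene, 80 °C, BHT) to give the 5-O-acetyl cycloadduct F1. Its tertiary α-ketol acetate, far more labile than the hindered spiro-lactone, is then removed by brief methanolysis (K2CO3 cat., MeOH, 0 °C), which comes back to the route at 23.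

Step 6 (Wessely acetoxylation). The yield is moderate, some attack occurs at C3, and the product is racemic, so half of the material is lost in step 7. The fallback sets out from 8 and uses a chiral carboxylate in place of acetate. Pb(OAc)4 is pre-exchanged with excess (S)-2-methoxy-2-phenylacetic acid (AcOH removed in vacuo) and then oxidises 8 in CH2Cl2 at 0 °C. This gives two diastereomeric o-quinol esters that are separated on silica, and the 5R isomer is (5R)-sorbicillinol (S)-O-methylmandelate F2. F2 is taken directly into the KOH/HCl protocol of step 16, where it is cleaved to 22, the point at which the fallback comes back to the route.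

Step 10 (Mitsunobu inversion). The allylic, neopentyl-like C3 centre may give SN2′ or elimination products. The fallback sets out from 13 and replaces substitution by an oxidation–reduction pair. Dess–Martin periodinane (or MnO2) in CH2Cl2 gives the enone methyl 3-dehydroshikimate 4,5-O-butane-2,3-diacetal F3. Luche reduction (NaBH4, CeCl3·7H2O, MeOH, −78 °C) then delivers hydride axially to give the equatorial 3-epi alcohol, which comes back to the route at 15; any natural epimer formed is 13 and is recycled.

## Further compounds

F1 | step 16 | 5-O-acetyl cycloadduct (tertiary acetate of 23) | C/C=C/C=C/C(O)=C1/C(=O)[C@@]2(C)C(=O)[C@](C)(OC(C)=O)[C@@H]1C[C@]21O[C@H]2C=C(C(=O)OC)C[C@@H](O)[C@@H]2OC1=O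
F2 | step 6 | (5R)-sorbicillinol (S)-O-methylmandelate | C/C=C/C=C/C(=O)C1=C[C@@](C)(OC(=O)[C@@H](OC)c2ccccc2)C(=O)C(C)=C1O
F3 | step 10 | methyl 3-dehydroshikimate 4,5-O-butane-2,3-diacetal (enone) | O=C1C=C(C(=O)OC)C[C@H]2O[C@](C)(OC)[C@@](C)(OC)O[C@H]12
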